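Compound numbers 1–21 are those of the steps and the compound list below; 21 is the target.

## The problem

Target 21 (C30H22O17) is a chain of five benzene rings, lettered A to E from the 2,4,6-trihydroxyphenyl end. The rings are joined only by four diaryl ether oxygens and carry thirteen free hydroxyls. There is no stereocentre, so only regiochemistry has to be controlled. The hard part is the ether bonds: of the eight ring carbons that bear a bridging oxygen, A1, B2, C4 and D2 lie between two oxygenated carbons and B1 and D1 next to one. Metal-mediated arylation of phenols is at its weakest in exactly this situation. Rings A, B, C and E are all 1,2,3,5-tetraoxygenated and ring D is pentaoxygenated, but the bridging oxygens sit at different places in each, so every ring must arrive with its oxygens placed and distinguishable. The free polyphenol, with pyrogallol- and hydroquinone-type rings, will not tolerate air in basic medium. All hydroxyls therefore stay masked to the end, and the last step must be non-basic and non-oxidising.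

Ring C makes a short convergent assembly possible. It is a hydroquinone whose C1 oxygen (to ring B) has hydrogen on both neighbouring carbons, while its C4 oxygen (to ring D) lies between the oxygenated carbons C3 and C5. In rings B and D the carbon para to the ring C junction carries a hydroxyl (B5 opposite B2, D4 opposite D1), and ring A shows the same relation (A4 opposite A1). A formyl group at such a position activates a fluoride for displacement and can afterwards be converted into the hydroxyl.

## Retrosynthesis

**21 from 20.** The eleven O–CH3 bonds of the undecamethyl ether 20 are cut last. Methyl is preferred to benzyl because all rings can then be bought with their oxygens in place, and because methyl ethers survive hot carbonate in dimethyl sulfoxide, peracid and copper. 20 is no simpler than 21 in skeleton; the cut only postpones the sensitivity of the polyphenol to the final flask. The forward reaction must cleave eleven aryl methyl ethers with a Lewis acid without touching the four diaryl ether bonds.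

**20 from 18.** The C–O bonds at B5 and D4 are traced back to C–CHO bonds in dialdehyde 18, through bis-formate 19. The formyl groups are kept this late because they are what makes the preceding disconnection possible. The forward oxidation requires aryl migration at both formyl carbons. Ring B offers a para aryloxy group for this, and ring D two ortho methoxy groups and a para aryloxy group.

**18 from 16, 8 and 14.** The two ether bonds at ring C, O–B2 and O–D1, are cut together. This is the most convergent cut available: it falls in the middle of the chain, divides it into fragments of two, one and two rings, and removes the two most hindered junctions at once. The neighbouring cuts at A1–O or D2–O–E1 would leave a four-ring chain still to be built linearly. Hydroquinone 16 is trivial, and fluoroaldehydes 8 and 14 each contain one ether bond. The forward step must arylate the unhindered oxygen of 16 with 8 first (through phenol 17) and then the hindered oxygen with 14, in one flask.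

**16 from 15.** The hydroquinone is air-sensitive and is made when needed by reducing the stable quinone 15. No skeletal bond is involved.

**8 from 6, 4, 3 and 1.** In fragment AB the A1–O bond is cut, giving ring B phenol 3 and a ring A electrophile. Transfer of an intact 2,4,6-trimethoxyphenyl group from boron or trivalent iodine was rejected: doubly ortho-substituted, very electron-rich aryl groups transfer poorly by either route. Ring A is instead made the way rings B and D are used later. Fluoroaldehyde 1 is attacked by the phenoxide of 3 to give 4, and the ring A formyl is then turned into the fourth oxygen (formate 5, phenol 6) and methylated (7). Ring B's own formyl must be masked as a dioxolane (3, from 2) during this. Otherwise the product of the arylation would again be a para-formyl fluoroarene competing with 1, and the two formyl groups could not be told apart in the oxidation. Converting ring A's formyl into a methoxy group before the key step also keeps a second formyl-activated ether carbon out of that step. Phenol 2 comes from 1 by cleavage of one of its two equivalent methyl ethers, so 1 supplies both rings.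

**14 from 12 and 13; 12 from 10 and 9.** In fragment DE the D2–O–E1 bond is cut on the ring E side. Ring E has no ortho substituent, so boronic acid 13 can be coupled to the hindered phenol 12 at room temperature under copper mediation. These conditions cannot displace the activated fluoride, whereas a hot basic coupling of a ring E phenoxide with bromide 10 would. Phenol 12 is reached from 9 by bromination at the position activated by both methoxy groups (10) and exchange of bromine for hydroxyl through boronate 11.

## Roads not taken

**Alternative 1:** Ring B would be built rather than bought. The cut runs through its B1–B6, B5–B6, B3–B4 and B2–B3 bonds and leads to diazo ketone A2 (4-(benzyloxy)-1-diazo-3-(2,4,6-trimethoxyphenoxy)but-3-en-2-one, alkene geometry immaterial) and ethoxyethyne A3.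

- *Forward key step:* Irradiation of A2 would trigger a Wolff rearrangement to a vinylketene. This adds A3 in a (2+2) cycloaddition, and the cyclobutenone opens and recloses by 6π electrocyclisation to phenol A1, 2-(benzyloxy)-5-ethoxy-3-(2,4,6-trimethoxyphenoxy)phenol (a Danheiser benzannulation).
- *Merits:* The four oxygens of ring B arrive fully differentiated (free at B3, benzyl at B2, ethyl at B5, aryl at B1), and the A–O–B bond is made on an acyclic precursor. In this respect the road is better than the chosen plan, which accepts a statistical monodemethylation in step 1.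
- *Weak points:* A2 is a sensitive, doubly oxygenated diazo enone that itself needs several steps. The benzannulation must tolerate two donor oxygens on the vinylketene. Above all, A1 solves only one ring: after debenzylation the B2 oxygen is a phenol between two oxygenated carbons and must still be joined to ring C, and the C–D and D–E ethers remain.
- *Comparison:* The chosen plan forms the two central ether bonds in one operation from purchased, fully oxygenated arenes, with a longest linear sequence of eight steps. This road would spend about that many on ring B alone.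

**Alternative 2:** Ring D would be made by ring expansion of a four-membered ring, the cut being the D1–D2 bond.

- *Forward key step:* Heating cyclobutenone A5 (racemic 4-{2-[4-(benzyloxy)-2,6-dimethoxyphenoxy]ethenyl}-2,3,4-trimethoxycyclobut-2-en-1-one) opens it to a dienylketene that electrocyclises and tautomerises to A4, 6-[4-(benzyloxy)-2,6-dimethoxyphenoxy]-2,3,4-trimethoxyphenol, free only at D2.
- *Merits:* This road is stronger exactly where the chosen plan is weakest. The hindered C4–O–D1 ether exists before ring D does, so no doubly flanked phenoxide has to attack a fluoroarene that two methoxy groups deactivate. The five oxygens of ring D are placed unambiguously, with D2 free for ring E.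
- *Weak points:* A5 requires a vinyl-metal reagent with an aryloxy group β to the metal, which is prone to eliminate aryloxide. The hindered aryl vinyl ether must itself be prepared. The D2 phenol of A4 is again flanked on both sides when ring E is attached. Ring C's benzyl ether must be removed and the B–C bond made separately.
- *Comparison:* The chosen plan is more convergent, uses commercial rings, and has a stepwise fallback for its hindered displacement. If that displacement failed even on isolated 17, this would be the road to turn to.

**Alternative 3:** Ring A would be built in polyketide fashion, the cut being the A1–A2 bond.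

- *Forward key step:* Excess LiN(iPr)2 would convert keto ester A7 (methyl 6-[2-(benzyloxy)-3,5-dimethoxyphenoxy]-3,5-dioxohexanoate) into a trianion. Its aryloxy-bearing terminal carbon attacks the ester carbonyl, and the triketone enolises to A6, 2-[2-(benzyloxy)-3,5-dimethoxyphenoxy]benzene-1,3,5-triol.
- *Merits:* The A1–O–B1 bond is made as an alkyl aryl ether by simple alkylation. For that one bond this is as good as or better than the five steps from 1 to 8, and ring A emerges without protecting groups.
- *Weak points:* The ester is deactivated by the adjacent enolate, so such Claisen closures are sluggish and compete with aldol-type modes. The road builds the simplest ring of the molecule de novo. The three free hydroxyls of A6 would have to be protected again before any further arylation. Ring B in A6 has no activating group, so the B2–O–C bond would need yet another method.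
- *Comparison:* The chosen plan pays five routine steps for fragment 8, but keeps every ring masked in one uniform way and retains the formyl handle that the central coupling needs.

Key step: step 10

Remark (assumption): arenes 1, 9, 13 and 15 are taken as purchasable; hydroquinone 16 is prepared fresh because it does not keep in air.

## Route

Step 1
Reactants: 1 4-fluoro-3,5-dimethoxybenzaldehyde
Product: 2 4-fluoro-3-hydroxy-5-methoxybenzaldehyde
Conditions: BBr3 (1.5–2 equiv, one equivalent being bound by the formyl oxygen), CH2Cl2, −78 to 0 °C, monitored; then H2O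
Reagents that add atoms: none
Why: Lewis-acid cleavage of an aryl methyl ether; the two methoxy groups are equivalent, and once one has become an aryloxyborane the ring is poorer in electrons and the second oxygen less basic, so limited reagent in the cold should stop mainly at the monophenol. Recovered 1 is reused in step 3.

Step 2
Reactants: 2 4-fluoro-3-hydroxy-5-methoxybenzaldehyde
Product: 3 5-(1,3-dioxolan-2-yl)-2-fluoro-3-methoxyphenol
Conditions: HOCH2CH2OH, p-TsOH·H2O (cat.), toluene, reflux, Dean–Stark trap
Reagents that add atoms: ethylene glycol, OCCO
Why: Acid-catalysed acetalisation with azeotropic removal of water, which a free phenol tolerates. The dioxolane removes the only acceptor para to fluorine, so the fluoride of 3 is inert in step 3.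

Step 3
Reactants: 3 5-(1,3-dioxolan-2-yl)-2-fluoro-3-methoxyphenol; 1 4-fluoro-3,5-dimethoxybenzaldehyde
Product: 4 4-[5-(1,3-dioxolan-2-yl)-2-fluoro-3-methoxyphenoxy]-3,5-dimethoxybenzaldehyde
Conditions: Cs2CO3, DMSO, 100 °C, argon
Reagents that add atoms: none
Why: Nucleophilic aromatic substitution (addition–elimination) of the unhindered phenoxide of 3 on the fluoride of 1, activated by the para formyl group. 3 cannot oligomerise because its own fluoride is not activated, and the only formyl group of the product sits on ring A.

Step 4
Reactants: 4 4-[5-(1,3-dioxolan-2-yl)-2-fluoro-3-methoxyphenoxy]-3,5-dimethoxybenzaldehyde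
Product: 6 4-[5-(1,3-dioxolan-2-yl)-2-fluoro-3-methoxyphenoxy]-3,5-dimethoxyphenol, via aryl formate 5 (not isolated)
Conditions: mCPBA (1.3 equiv), CH2Cl2, 0 °C to rt; then K2CO3 (cat.), MeOH, rt
Reagents that add atoms: meta-chloroperoxybenzoic acid, OOC(=O)c1cccc(Cl)c1
Why: Baeyer–Villiger (Dakin-type) oxidation: the ring A formyl has a para aryloxy and two meta methoxy groups, as in 3,4,5-trialkoxybenzaldehydes, so the aryl group migrates to give formate 5, which mild methanolysis cleaves. The dioxolane is inert to peracid and base; should some of it hydrolyse, the freed ring B formyl (para to fluorine, no ortho or para oxygen) is a poor substrate for this oxidation and is regenerated in step 5 anyway.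

Step 5
Reactants: 6 4-[5-(1,3-dioxolan-2-yl)-2-fluoro-3-methoxyphenoxy]-3,5-dimethoxyphenol
Product: 8 4-fluoro-3-methoxy-5-(2,4,6-trimethoxyphenoxy)benzaldehyde, via methylated dioxolane 7 (not isolated)
Conditions: MeI, K2CO3, acetone, reflux; then 1 M HCl, THF, rt
Reagents that add atoms: iodomethane, CI
Why: Williamson methylation of the only free phenol, then aqueous acid hydrolysis of the dioxolane, which diaryl and methyl ethers survive. This unveils the formyl group that activates the ring B fluoride for the key step.

Step 6
Reactants: 9 4-fluoro-2,6-dimethoxybenzaldehyde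
Product: 10 3-bromo-4-fluoro-2,6-dimethoxybenzaldehyde
Conditions: NBS (1.0 equiv), MeCN, 0 °C to rt, dark
Reagents that add atoms: N-bromosuccinimide, O=C1CCC(=O)N1Br
Why: Electrophilic aromatic bromination: C3 (equivalent to C5) is ortho to one methoxy group and para to the other, and the monobromide is less reactive than 9, so one equivalent should stop at 10.

Step 7
Reactants: 10 3-bromo-4-fluoro-2,6-dimethoxybenzaldehyde
Product: 12 4-fluoro-3-hydroxy-2,6-dimethoxybenzaldehyde, via aryl pinacol boronate 11 (not isolated)
Conditions: B2pin2, PdCl2(dppf) (5 mol%), KOAc, 1,4-dioxane, 90 °C; then NaBO3·4H2O, THF–H2O, rt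
Reagents that add atoms: bis(pinacolato)diboron (boryl group of 11 only), CC1(C)OB(OC1(C)C)B1OC(C)(C)C(C)(C)O1; sodium perborate (hydroxyl oxygen of 12), [Na+].[Na+].O[B-]1(O)OO[B-](O)(O)OO1
Why: Miyaura borylation of the aryl bromide followed by oxidation of the C–B bond with perborate, which is mild enough to spare the aldehyde and the activated fluoride. Direct hydroxylation with hydroxide is avoided because hydroxide would displace the fluoride.

Step 8
Reactants: 12 4-fluoro-3-hydroxy-2,6-dimethoxybenzaldehyde; 13 3,4,5-trimethoxyphenylboronic acid
Product: 14 4-fluoro-2,6-dimethoxy-3-(3,4,5-trimethoxyphenoxy)benzaldehyde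
Conditions: Cu(OAc)2 (1.0 equiv), pyridine (5 equiv), 4 Å molecular sieves, CH2Cl2, dry air, rt; 13 in excess (2–3 equiv)
Reagents that add atoms: none
Why: Chan–Lam coupling: oxidative copper-mediated O-arylation that tolerates ortho-substituted phenols when the boronic acid, as here, has no ortho substituent. At room temperature with an amine base the activated fluoride is not displaced, and air returns the copper to the divalent state.

Step 9
Reactants: 15 2,6-dimethoxy-1,4-benzoquinone
Product: 16 2,6-dimethoxybenzene-1,4-diol
Conditions: H2 (1 atm), Pd/C (10 wt%), THF, rt; filtered under argon and used at once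
Reagents that add atoms: none
Why: Catalytic hydrogenation of a quinone to its hydroquinone, a clean two-electron reduction without by-product. The product stays under argon and goes directly into step 10.

Step 10
Reactants: 16 2,6-dimethoxybenzene-1,4-diol; 8 4-fluoro-3-methoxy-5-(2,4,6-trimethoxyphenoxy)benzaldehyde; 14 4-fluoro-2,6-dimethoxy-3-(3,4,5-trimethoxyphenoxy)benzaldehyde
Product: 18 4-{4-[4-formyl-2-methoxy-6-(2,4,6-trimethoxyphenoxy)phenoxy]-2,6-dimethoxyphenoxy}-2,6-dimethoxy-3-(3,4,5-trimethoxyphenoxy)benzaldehyde, via mono-arylated phenol 17 (not isolated)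
Conditions: 16 (1.1 equiv), 8 (1.0 equiv), Cs2CO3 (1.1 equiv), degassed DMSO, 4 Å molecular sieves, 90 °C until 8 is consumed; then 14 (1.3 equiv), Cs2CO3 (1.5 equiv), 130 °C
Reagents that add atoms: none
Why: Each C–O bond forms by addition–elimination: a phenoxide adds to the fluorine-bearing carbon, the charge of the Meisenheimer complex is taken up by the para formyl group, and fluoride leaves. The closest known reaction type is the arylation of phenoxides with 4-fluorobenzaldehydes in dipolar aprotic solvents, the first half of the classical 4-aryloxyphenol synthesis; here two such displacements run consecutively in one flask, no ring is closed and no stereocentre is made. The step needs site selectivity between the two oxygens of 16: with about one equivalent of base the phenoxide sits mainly on the oxygen meta to the methoxy groups, which is the more acidic one, and this is also the only oxygen that can readily reach the fluoride of 8, whose carbon lies between OMe and OAr. 8 is the limiting component and is consumed, giving 17, before 14 and more base are added, so the order of addition decides which fluoroarene ends on which oxygen. The remaining 2,6-dimethoxyphenoxide of 17 is hindered but electron-rich, and in 14 it meets a fluoride with one unsubstituted ortho position, which is why this pairing is left for the hotter second stage. Fluoride is a far better leaving group than aryloxide in this mechanism, so the diaryl ethers already standing para to formyl groups should not exchange, and the aldehydes have no α-hydrogen and are inert to carbonate in dry DMSO. Air and water are excluded to prevent oxidation of the hydroquinone anion and hydrolysis of the fluorides.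

Step 11
Reactants: 18 4-{4-[4-formyl-2-methoxy-6-(2,4,6-trimethoxyphenoxy)phenoxy]-2,6-dimethoxyphenoxy}-2,6-dimethoxy-3-(3,4,5-trimethoxyphenoxy)benzaldehyde
Product: 20 4-{4-[4-hydroxy-2-methoxy-6-(2,4,6-trimethoxyphenoxy)phenoxy]-2,6-dimethoxyphenoxy}-2,6-dimethoxy-3-(3,4,5-trimethoxyphenoxy)phenol, via bis-formate 19 (not isolated)
Conditions: mCPBA (3 equiv), CH2Cl2, 0 °C to rt; then K2CO3 (cat.), MeOH, 0 °C, argon
Reagents that add atoms: meta-chloroperoxybenzoic acid, OOC(=O)c1cccc(Cl)c1
Why: Double Baeyer–Villiger (Dakin-type) oxidation: the ring B formyl has a para aryloxy group and the ring D formyl two ortho methoxy groups and a para aryloxy group, so in both the electron-rich aryl group migrates to oxygen. Bis-formate 19 is cleaved by catalytic carbonate in methanol, under argon because the new phenols are electron-rich.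

Step 12
Reactants: 20 4-{4-[4-hydroxy-2-methoxy-6-(2,4,6-trimethoxyphenoxy)phenoxy]-2,6-dimethoxyphenoxy}-2,6-dimethoxy-3-(3,4,5-trimethoxyphenoxy)phenol
Product: 21 5-{4-[2,4-dihydroxy-6-(2,4,6-trihydroxyphenoxy)phenoxy]-2,6-dihydroxyphenoxy}-4-(3,4,5-trihydroxyphenoxy)benzene-1,2,3-triol
Conditions: BBr3 (large excess), CH2Cl2, −78 °C to rt; then H2O at 0 °C; isolation with degassed solvents (reversed-phase silica or Sephadex LH-20)
Reagents that add atoms: none
Why: Exhaustive Lewis-acid demethylation: each aryl methyl ether is cleaved through its O–B complex by bromide attack at methyl, while the diaryl ether bonds offer no sp3 carbon and remain. The acidic, non-oxidising work-up protects the polyphenol.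

## Compound list

1 | 4-fluoro-3,5-dimethoxybenzaldehyde | COc1cc(C=O)cc(OC)c1F | starting material
2 | 4-fluoro-3-hydroxy-5-methoxybenzaldehyde | COc1cc(C=O)cc(O)c1F | intermediate
3 | 5-(1,3-dioxolan-2-yl)-2-fluoro-3-methoxyphenol | COc1cc(C2OCCO2)cc(O)c1F | intermediate
4 | 4-[5-(1,3-dioxolan-2-yl)-2-fluoro-3-methoxyphenoxy]-3,5-dimethoxybenzaldehyde | COc1cc(C=O)cc(OC)c1Oc1cc(C2OCCO2)cc(OC)c1F | intermediate
5 | 4-[5-(1,3-dioxolan-2-yl)-2-fluoro-3-methoxyphenoxy]-3,5-dimethoxyphenyl formate | COc1cc(OC=O)cc(OC)c1Oc1cc(C2OCCO2)cc(OC)c1F | intermediate
6 | 4-[5-(1,3-dioxolan-2-yl)-2-fluoro-3-methoxyphenoxy]-3,5-dimethoxyphenol | COc1cc(O)cc(OC)c1Oc1cc(C2OCCO2)cc(OC)c1F | intermediate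
7 | 2-[4-fluoro-3-methoxy-5-(2,4,6-trimethoxyphenoxy)phenyl]-1,3-dioxolane | COc1cc(OC)c(Oc2cc(C3OCCO3)cc(OC)c2F)c(OC)c1 | intermediate
8 | 4-fluoro-3-methoxy-5-(2,4,6-trimethoxyphenoxy)benzaldehyde | COc1cc(OC)c(Oc2cc(C=O)cc(OC)c2F)c(OC)c1 | intermediate
9 | 4-fluoro-2,6-dimethoxybenzaldehyde | COc1cc(F)cc(OC)c1C=O | starting material
10 | 3-bromo-4-fluoro-2,6-dimethoxybenzaldehyde | COc1cc(F)c(Br)c(OC)c1C=O | intermediate
11 | 4-fluoro-2,6-dimethoxy-3-(4,4,5,5-tetramethyl-1,3,2-dioxaborolan-2-yl)benzaldehyde | COc1cc(F)c(B2OC(C)(C)C(C)(C)O2)c(OC)c1C=O | intermediate
12 | 4-fluoro-3-hydroxy-2,6-dimethoxybenzaldehyde | COc1cc(F)c(O)c(OC)c1C=O | intermediate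
13 | 3,4,5-trimethoxyphenylboronic acid | COc1cc(B(O)O)cc(OC)c1OC | starting material
14 | 4-fluoro-2,6-dimethoxy-3-(3,4,5-trimethoxyphenoxy)benzaldehyde | COc1cc(F)c(Oc2cc(OC)c(OC)c(OC)c2)c(OC)c1C=O | intermediate
15 | 2,6-dimethoxy-1,4-benzoquinone | COC1=CC(=O)C=C(OC)C1=O | starting material
16 | 2,6-dimethoxybenzene-1,4-diol | COc1cc(O)cc(OC)c1O | intermediate
17 | 4-(4-hydroxy-3,5-dimethoxyphenoxy)-3-methoxy-5-(2,4,6-trimethoxyphenoxy)benzaldehyde | COc1cc(OC)c(Oc2cc(C=O)cc(OC)c2Oc2cc(OC)c(O)c(OC)c2)c(OC)c1 | intermediate
18 | 4-{4-[4-formyl-2-methoxy-6-(2,4,6-trimethoxyphenoxy)phenoxy]-2,6-dimethoxyphenoxy}-2,6-dimethoxy-3-(3,4,5-trimethoxyphenoxy)benzaldehyde | COc1cc(OC)c(Oc2cc(C=O)cc(OC)c2Oc2cc(OC)c(Oc3cc(OC)c(C=O)c(OC)c3Oc3cc(OC)c(OC)c(OC)c3)c(OC)c2)c(OC)c1 | intermediate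
19 | 4-{4-[4-(formyloxy)-2-methoxy-6-(2,4,6-trimethoxyphenoxy)phenoxy]-2,6-dimethoxyphenoxy}-2,6-dimethoxy-3-(3,4,5-trimethoxyphenoxy)phenyl formate | COc1cc(OC)c(Oc2cc(OC=O)cc(OC)c2Oc2cc(OC)c(Oc3cc(OC)c(OC=O)c(OC)c3Oc3cc(OC)c(OC)c(OC)c3)c(OC)c2)c(OC)c1 | intermediate
20 | 4-{4-[4-hydroxy-2-methoxy-6-(2,4,6-trimethoxyphenoxy)phenoxy]-2,6-dimethoxyphenoxy}-2,6-dimethoxy-3-(3,4,5-trimethoxyphenoxy)phenol | COc1cc(OC)c(Oc2cc(O)cc(OC)c2Oc2cc(OC)c(Oc3cc(OC)c(O)c(OC)c3Oc3cc(OC)c(OC)c(OC)c3)c(OC)c2)c(OC)c1 | intermediate
21 | 5-{4-[2,4-dihydroxy-6-(2,4,6-trihydroxyphenoxy)phenoxy]-2,6-dihydroxyphenoxy}-4-(3,4,5-trihydroxyphenoxy)benzene-1,2,3-triol | Oc1cc(O)c(Oc2cc(O)cc(O)c2Oc2cc(O)c(Oc3cc(O)c(O)c(O)c3Oc3cc(O)c(O)c(O)c3)c(O)c2)c(O)c1 | target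

## Step count and least certain steps

Total: 12 steps. Longest linear sequence: 8 steps (steps 1, 2, 3, 4, 5, 10, 11, 12). The branches through 9 (steps 6–8) and 15 (step 9) are shorter.

**Step 10 (key step).** Two things are most likely to go wrong. The first is loss of site selectivity in the first stage, by arylation of the hindered oxygen or double arylation of 16. The second is a second displacement that stalls, because the fluoride of 14 is deactivated by two methoxy groups conjugated with its formyl group and the nucleophile is flanked on both sides. Hydrolysis of the fluoride by traces of water, or exchange at the formyl-activated ether carbons, would then catch up and give a mixture that cannot be resolved from one pot.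

Fallback: the two bonds are made in separate operations with the hindered oxygen masked, setting out from 8.
- Purchased 4-hydroxy-3,5-dimethoxybenzaldehyde is protected (MOMCl, iPr2NEt, CH2Cl2) as 3,5-dimethoxy-4-(methoxymethoxy)benzaldehyde F1.
- Oxidation with mCPBA gives 3,5-dimethoxy-4-(methoxymethoxy)phenyl formate F2, and methanolysis (K2CO3, MeOH) gives 3,5-dimethoxy-4-(methoxymethoxy)phenol F3.
- F3 and 8 (Cs2CO3, DMSO, 90 °C) give 4-[3,5-dimethoxy-4-(methoxymethoxy)phenoxy]-3-methoxy-5-(2,4,6-trimethoxyphenoxy)benzaldehyde F4, in which only one oxygen of ring C could react.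
- Aqueous HCl in THF removes the methoxymethyl group and gives 17, now isolated and purified.
- 17 is arylated on its own with an excess of 14 (Cs2CO3, DMSO, 130 °C), which returns to the route at 18.

**Step 12.** Eleven ether cleavages must all go to completion. Incomplete demethylation at the most crowded methoxy groups and oxidative degradation of the polyphenol during chromatography are the likely failures. Fallback, setting out from 20: the crude BBr3 product is acetylated exhaustively (Ac2O, pyridine) to the tridecaacetate 5-{4-[2,4-diacetoxy-6-(2,4,6-triacetoxyphenoxy)phenoxy]-2,6-diacetoxyphenoxy}-4-(3,4,5-triacetoxyphenoxy)benzene-1,2,3-triyl triacetate F5. F5 is stable to air and silica and separates from partly methylated material. Methanolysis with HCl in MeOH under argon then returns to the route at 21.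

**Step 8.** Protodeboronation and oxidative homocoupling of 13 may outrun C–O bond formation at the phenol, which is flanked by methoxy and fluorine. Fallback, setting out from 10 (it also bypasses step 7): the aldehyde is masked with ethylene glycol (p-TsOH, toluene, reflux) as 2-(3-bromo-4-fluoro-2,6-dimethoxyphenyl)-1,3-dioxolane F6, whose fluoride is no longer activated. Palladium-catalysed diaryl ether formation with purchased 3,4,5-trimethoxyphenol (Pd(OAc)2, 2-di-tert-butylphosphino-2′,4′,6′-triisopropylbiphenyl, K3PO4, toluene, 100 °C) gives 2-[4-fluoro-2,6-dimethoxy-3-(3,4,5-trimethoxyphenoxy)phenyl]-1,3-dioxolane F7. Aqueous HCl in THF returns to the route at 14.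

**Step 1.** Cleavage of one of two equivalent ethers may over-run to the diol or stop short, giving a statistical mixture that costs material. Fallback, setting out from 1: the aldehyde is first converted (ethylene glycol, p-TsOH, toluene, reflux) into 2-(4-fluoro-3,5-dimethoxyphenyl)-1,3-dioxolane F8, whose fluoride is unactivated. Nucleophilic demethylation with NaSEt in DMF at about 110 °C stops after one methyl group, because the phenoxide formed makes the second aryloxide a poor leaving group. This returns to the route at 3 and also replaces step 2.

## Further compounds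

F1 | step 10 | 3,5-dimethoxy-4-(methoxymethoxy)benzaldehyde | COCOc1c(OC)cc(C=O)cc1OC
F2 | step 10 | 3,5-dimethoxy-4-(methoxymethoxy)phenyl formate | COCOc1c(OC)cc(OC=O)cc1OC
F3 | step 10 | 3,5-dimethoxy-4-(methoxymethoxy)phenol | COCOc1c(OC)cc(O)cc1OC
F4 | step 10 | 4-[3,5-dimethoxy-4-(methoxymethoxy)phenoxy]-3-methoxy-5-(2,4,6-trimethoxyphenoxy)benzaldehyde | COCOc1c(OC)cc(Oc2c(OC)cc(C=O)cc2Oc2c(OC)cc(OC)cc2OC)cc1OC
F5 | step 12 | 5-{4-[2,4-diacetoxy-6-(2,4,6-triacetoxyphenoxy)phenoxy]-2,6-diacetoxyphenoxy}-4-(3,4,5-triacetoxyphenoxy)benzene-1,2,3-triyl triacetate | CC(=O)Oc1cc(OC(C)=O)c(Oc2cc(OC(C)=O)cc(OC(C)=O)c2Oc2cc(OC(C)=O)c(Oc3cc(OC(C)=O)c(OC(C)=O)c(OC(C)=O)c3Oc3cc(OC(C)=O)c(OC(C)=O)c(OC(C)=O)c3)c(OC(C)=O)c2)c(OC(C)=O)c1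
F6 | step 8 | 2-(3-bromo-4-fluoro-2,6-dimethoxyphenyl)-1,3-dioxolane | COc1cc(F)c(Br)c(OC)c1C1OCCO1
F7 | step 8 | 2-[4-fluoro-2,6-dimethoxy-3-(3,4,5-trimethoxyphenoxy)phenyl]-1,3-dioxolane | COc1cc(F)c(Oc2cc(OC)c(OC)c(OC)c2)c(OC)c1C1OCCO1
F8 | step 1 | 2-(4-fluoro-3,5-dimethoxyphenyl)-1,3-dioxolane | COc1cc(C2OCCO2)cc(OC)c1F
A1 | alternative 1 | 2-(benzyloxy)-5-ethoxy-3-(2,4,6-trimethoxyphenoxy)phenol | CCOc1cc(O)c(OCc2ccccc2)c(Oc2c(OC)cc(OC)cc2OC)c1
A2 | alternative 1 | 4-(benzyloxy)-1-diazo-3-(2,4,6-trimethoxyphenoxy)but-3-en-2-one (alkene geometry not fixed) | [N-]=[N+]=CC(=O)C(=COCc1ccccc1)Oc1c(OC)cc(OC)cc1OC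
A3 | alternative 1 | ethoxyethyne | CCOC#C
A4 | alternative 2 | 6-[4-(benzyloxy)-2,6-dimethoxyphenoxy]-2,3,4-trimethoxyphenol | COc1cc(Oc2c(OC)cc(OCc3ccccc3)cc2OC)c(O)c(OC)c1OC
A5 | alternative 2 | 4-{2-[4-(benzyloxy)-2,6-dimethoxyphenoxy]ethenyl}-2,3,4-trimethoxycyclobut-2-en-1-one (racemic, alkene geometry not fixed) | COC1=C(OC)C(OC)(C=COc2c(OC)cc(OCc3ccccc3)cc2OC)C1=O
A6 | alternative 3 | 2-[2-(benzyloxy)-3,5-dimethoxyphenoxy]benzene-1,3,5-triol | Oc1cc(O)c(Oc2cc(OC)cc(OC)c2OCc2ccccc2)c(O)c1
A7 | alternative 3 | methyl 6-[2-(benzyloxy)-3,5-dimethoxyphenoxy]-3,5-dioxohexanoate | COC(=O)CC(=O)CC(=O)COc1cc(OC)cc(OC)c1OCc1ccccc1
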